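**Plan**
Germacranolide numbering is used: C1 ring ketone, C2/C3 CH2CH2, C4/C5 oxirane (CH3 on C4), C6 lactone carbinol, C7, C8 tiglate carbinol, C9, C10 C(CH3)(OAc), C11/C12/C13 lactone α-carbon, carbonyl and CH2OAc.
Retrosynthesis: remove the oxirane oxygen (giving the 4Z alkene) and the two acetates; cut the ten-membered ring between C3 and C4; then cut the C8 ester, the C4=C5 alkene (Wittig), and the C7–C8 and C11–C13 bonds on the lactone.
Enabling feature: C3 is the β-carbon of the C1 ring ketone and C4 is an alkene-derived oxirane carbon, so a cyclopropanol made of C1, C2 and C3 is a latent C3 homoenolate (strain release with polarity reversal) that can be joined to a (Z)-C4 alkenyl iodide.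
Forward: (R)-citramalic acid gives fragment B (C8 dithiane–C9–C10–cyclopropanol); a three-component union with butenolide fragment A (C5, C6, C7, C11, C12) and a C13 electrophile builds the γ-lactone first; C5 becomes the iodoalkene and C8 the tiglate; the ten-membered carbocycle is then closed; acetates and the oxirane come last.
Stereochemistry: C10 from (R)-citramalic acid; C6 from (S)-5-(hydroxymethyl)furan-2(5H)-one; C7 and C11 by anti addition and anti alkylation on the lactone; C8 by 1,3-syn reduction from C10; C4=C5 Z from the iodo-Wittig; C4/C5 from a chiral dioxirane.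

Key step: step 15

Remark: the SMILES is read as the 8-tiglate ((E)-2-methylbut-2-enoate) of a cis-oxirane (C3 and C6 on the same side, 4R,5S), so its alkene precursor must be 4Z.

Step 1
Reactants: 1 (R)-citramalic acid
Product: 2 2-[(4R)-2,2,4-trimethyl-5-oxo-1,3-dioxolan-4-yl]acetic acid
Conditions: Me2C(OMe)2, TsOH·H2O (cat.), rt
Reagents that add atoms: 2,2-dimethoxypropane, COC(C)(C)OC
Why: Acid-catalysed acetalisation ties the α-hydroxy acid into a 1,3-dioxolan-4-one and leaves the CH2CO2H arm free, which differentiates the two carboxyls of the chiral-pool acid whose stereocentre becomes C10.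

Step 2
Reactants: 2 dioxolanone acid
Product: 3 (3R)-3-hydroxy-4-methoxy-3-methyl-4-oxobutanoic acid
Conditions: NaOMe (2.2 equiv), MeOH, 0 °C → rt; then 1 M HCl
Reagents that add atoms: sodium methoxide, C[O-].[Na+]
Why: Methoxide opens the activated dioxolanone carbonyl (transesterification with loss of acetone) while the other carboxyl is shielded as its carboxylate, giving the 1-methyl ester that will become the cyclopropanol carbon C1.

Step 3
Reactants: 3 half ester
Product: 4 methyl (2R)-3-(1,3-dithian-2-yl)-2-hydroxy-2-methylpropanoate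
Conditions: BH3·SMe2, HS(CH2)3SH, THF, 0 °C → rt (gives 1,3,2-dithiaborinane·SMe2); then 3, SnCl2 (20 mol%), rt
Reagents that add atoms: propane-1,3-dithiol, SCCCS
Why: Direct reductive dithioacetalisation of a carboxylic acid: the dithiaborinane reduces only the free acid through its acyloxyborane and transfers the dithiol in the same operation, the methyl ester being inert, so C8 arrives at the aldehyde oxidation level as a dithiane.

Step 4
Reactants: 4 dithiane ester
Product: 5 1-[(2R)-1-(1,3-dithian-2-yl)-2-hydroxypropan-2-yl]cyclopropan-1-ol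
Conditions: EtMgBr (5 equiv), Ti(OiPr)4 (1 equiv), THF, 0 °C → rt
Reagents that add atoms: ethylmagnesium bromide, CC[Mg]Br
Why: Kulinkovich cyclopropanation: the titanacyclopropane from EtMgBr and Ti(OiPr)4 adds twice to the ester carbonyl to build the cyclopropanol (C1, C2, C3), the extra Grignard covering the tertiary hydroxyl and the quaternary stereocentre staying untouched.

Step 5
Reactants: 5 cyclopropanol diol
Product: 7 2-[(2R)-2-[(triethylsilyl)oxy]-2-{1-[(triisopropylsilyl)oxy]cyclopropyl}propyl]-1,3-dithiane (fragment B), via mono-TIPS ether 6 (not isolated)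
Conditions: TIPSOTf (1.05 equiv), 2,6-lutidine, CH2Cl2, −78 → 0 °C; then TESOTf (1.5 equiv), 0 °C
Reagents that add atoms: triisopropylsilyl trifluoromethanesulfonate, CC(C)[Si](OS(=O)(=O)C(F)(F)F)(C(C)C)C(C)C; triethylsilyl trifluoromethanesulfonate, CC[Si](CC)(CC)OS(=O)(=O)C(F)(F)F
Why: Silyl ether formation in order of accessibility: the bulky triflate should react only with the less hindered, more acidic cyclopropanol, and the smaller TES triflate then caps the tertiary C10 hydroxyl, giving two silyl ethers that can later be removed separately.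

Step 6
Reactants: 8 (5S)-5-(hydroxymethyl)furan-2(5H)-one
Product: 9 (5S)-5-{[(triethylsilyl)oxy]methyl}furan-2(5H)-one (fragment A)
Conditions: TESCl, imidazole, CH2Cl2, 0 °C
Reagents that add atoms: chlorotriethylsilane, CC[Si](Cl)(CC)CC
Why: Routine silylation of the primary alcohol; the TES ether is chosen because a primary TES ether can later be oxidised directly to the aldehyde.

Step 7
Reactants: 7 fragment B; 9 fragment A
Product: 12 all-trans lactone adduct (CH2OTES on C6; dithiane carbon C8 on C7; CH2OPMB on C11), via 2-lithio-1,3-dithiane 10 (not isolated), via lithium enolate 11 (not isolated)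
Conditions: 7, t-BuLi, THF/HMPA (10:1), −78 °C; 9, −78 °C; then 4-MeOC6H4CH2OCH2Cl, −78 → −40 °C; aq. NH4Cl
Reagents that add atoms: 4-methoxybenzyl chloromethyl ether, COc1ccc(COCCl)cc1
Why: Tandem Michael addition and enolate alkylation: the lithiated dithiane (acyl anion equivalent for C8) adds to the butenolide anti to the C6 CH2OTES group, which sets C7, and the lactone enolate is then alkylated anti to the new C7 substituent, which sets C11 and gives the all-trans lactone.

Step 8
Reactants: 12 lactone adduct
Product: 13 C5 aldehyde (formyl group on C6)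
Conditions: (COCl)2, DMSO, CH2Cl2, −78 → −35 °C; Et3N, −78 °C → rt
Reagents that add atoms: none
Why: Direct Swern oxidation of a silyl ether: activated DMSO cleaves and oxidises the primary TES ether in one operation while the tertiary TES ether, the TIPS ether, the PMB ether and the dithiane persist.

Step 9
Reactants: 13 aldehyde
Product: 14 (Z)-iodoalkene (C6–CH=C(I)CH3, iodine cis to C6)
Conditions: [Ph3PEt]I, n-BuLi, THF, rt; I2, −78 °C; NaN(SiMe3)2, −20 °C; then 13, −78 → −20 °C
Reagents that add atoms: ethyltriphenylphosphonium iodide, CC[P+](c1ccccc1)(c1ccccc1)c1ccccc1.[I-]; iodine, II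
Why: Stork–Zhao-type Wittig olefination with the α-iodo ylide should give the (Z)-2-iodoalkene under kinetic control through the cis-oxaphosphetane, which fixes the alkene geometry that the oxirane will inherit.

Step 10
Reactants: 14 iodoalkene dithiane
Product: 15 C8 ketone (C10 OTES, cyclopropyl OTIPS)
Conditions: MeI, CaCO3, MeCN/H2O (9:1), 45 °C
Reagents that add atoms: water, O
Why: Alkylative dithioacetal hydrolysis: S-methylation makes the dithiane a leaving group and water releases the ketone under near-neutral conditions without oxidant or soft metal, so the siloxycyclopropane, the alkenyl iodide and the base-sensitive β-acyloxy ketone survive.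

Step 11
Reactants: 15 ketone
Product: 16 β-hydroxy ketone (free C10 tertiary hydroxyl)
Conditions: HF·pyridine, pyridine, THF, 0 °C
Reagents that add atoms: none
Why: Selective desilylation: buffered fluoride removes the TES ether much faster than the TIPS ether and unmasks the C10 hydroxyl that must direct the reduction, while the cyclopropanol stays protected.

Step 12
Reactants: 16 β-hydroxy ketone
Product: 18 (8S,10R)-8,10-syn-diol, via diethylboron chelate 17 (not isolated)
Conditions: Et2BOMe, THF/MeOH (4:1), −78 °C; NaBH4, −78 °C; then MeOH, evaporation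
Reagents that add atoms: none
Why: Narasaka–Prasad reduction: the boron chelate of the β-hydroxy ketone adopts a half-chair with the bulky cyclopropyl carbon equatorial and external hydride adds axially, which should give the 1,3-syn diol and so the (S) configuration at C8 under control of C10.

Step 13
Reactants: 18 syn-diol; 19 tiglic acid
Product: 20 (8S)-8-O-tiglate (free C10 hydroxyl, TIPS-protected cyclopropanol)
Conditions: 19, 2,4,6-Cl3C6H2COCl, Et3N, toluene, rt; then 18, DMAP, rt
Reagents that add atoms: none
Why: Yamaguchi esterification acylates the secondary C8 hydroxyl with retention while the tertiary C10 hydroxyl is too hindered to react, and the tiglate, being the stable E isomer, cannot scramble under DMAP.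

Step 14
Reactants: 20 tiglate
Product: 21 cyclisation precursor ((Z)-alkenyl iodide with free cyclopropanol)
Conditions: Bu4NF, AcOH, THF, 0 °C → rt
Reagents that add atoms: none
Why: Fluoride cleaves the TIPS ether to free the cyclopropanol, and buffering with acetic acid protects the tiglate, the lactone and the β-alkoxy lactone from base.

Step 15
Reactants: 21 cyclisation precursor
Product: 22 (4Z)-macrocycle (1-oxo-10-hydroxy-8-tigloyloxy-13-PMB-oxy ten-membered carbocycle fused to the lactone)
Conditions: Pd(OAc)2 (15 mol%), XPhos (30 mol%), Cs2CO3, toluene, 80 °C, slow addition (0.002 M)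
Reagents that add atoms: none
Why: Proposed new method: zerovalent palladium inserts into the C4–I bond, the cyclopropanolate replaces iodide on divalent palladium, strain-driven β-carbon elimination opens the three-membered ring (C1, C2, C3) to a palladium homoenolate with the metal on C3, and C(sp3)–C(sp2) reductive elimination forms the C3–C4 bond and the C1 ketone. The closest known reaction type is the intermolecular palladium-catalysed ring-opening cross-coupling of cyclopropanols with aryl and alkenyl halides, here run intramolecularly at high dilution. The ten-membered carbocycle closes by reductive elimination from an eleven-membered palladacycle, an endo closure in which both alkene carbons become ring members; the trans-fused lactone and the quaternary C10 hold the two arms in a turn. No stereocentre is created, but the alkenyl–palladium bond keeps its geometry, so C3 replaces iodine cis to C6 and the 4Z alkene needed for the cis-oxirane is fixed by step 9. The step needs ring closure to outrun β-hydride elimination of the homoenolate (enone plus reduced alkene) and oligomerisation: the bulky biarylphosphine speeds reductive elimination and slow addition keeps the substrate concentration low. The two cyclopropane CH2 groups are equivalent, so ring opening has no regiochemical issue, and the tiglate, lactone, PMB ether and free C10 hydroxyl should be inert to the carbonate base.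

Step 16
Reactants: 22 macrocycle
Product: 23 13-alcohol
Conditions: DDQ, CH2Cl2/pH 7 buffer, 0 °C → rt
Reagents that add atoms: none
Why: Oxidative PMB ether cleavage (hydride abstraction by DDQ, then hydrolysis) frees the C13 hydroxyl while the trisubstituted alkene, the tiglate and the α-ketol are inert.

Step 17
Reactants: 23 diol (C10 tertiary OH, C13 primary OH)
Product: 24 10,13-diacetate (4Z alkene)
Conditions: Ac2O, Sc(OTf)3 (2 mol%), MeCN, −20 °C
Reagents that add atoms: acetic anhydride, CC(=O)OC(C)=O
Why: Lewis acid-catalysed acylation acetylates the primary C13 and the hindered tertiary C10 hydroxyl in one operation without base, so the new β-acetoxy lactone cannot eliminate to the α-methylene lactone.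

Step 18
Reactants: 24 diacetate alkene
Product: 25 target CNP0305680.1
Conditions: L-fructose-derived ketone catalyst (1,2:4,5-di-O-isopropylidene-β-L-erythro-2,3-hexodiulo-2,6-pyranose, 30 mol%), KHSO5 (as 2KHSO5·KHSO4·K2SO4), K2CO3/AcOH buffer (pH ≈ 9.3), MeCN/CH2(OMe)2/H2O, 0 °C
Reagents that add atoms: potassium peroxymonosulfate, [K+].[O-]S(=O)(=O)OO
Why: Shi epoxidation: the chiral dioxirane oxidises only the electron-rich trisubstituted C4=C5 alkene through a spiro transition state, and for this 1-methylcycloalkene-type olefin the L-fructose-derived ketone should deliver oxygen to the α-face to give (4R,5S), the Z geometry fixing C3 and C6 cis on the oxirane.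

**Compound list**
1 | (R)-citramalic acid, (2R)-2-hydroxy-2-methylbutanedioic acid | OC(=O)C[C@@](C)(O)C(=O)O | starting material
2 | 2-[(4R)-2,2,4-trimethyl-5-oxo-1,3-dioxolan-4-yl]acetic acid | CC1(C)O[C@](C)(CC(=O)O)C(=O)O1 | intermediate
3 | (3R)-3-hydroxy-4-methoxy-3-methyl-4-oxobutanoic acid | OC(=O)C[C@@](C)(O)C(=O)OC | intermediate
4 | methyl (2R)-3-(1,3-dithian-2-yl)-2-hydroxy-2-methylpropanoate | S1CCCSC1C[C@@](C)(O)C(=O)OC | intermediate
5 | 1-[(2R)-1-(1,3-dithian-2-yl)-2-hydroxypropan-2-yl]cyclopropan-1-ol | S1CCCSC1C[C@@](C)(O)C2(O)CC2 | intermediate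
6 | (2R)-1-(1,3-dithian-2-yl)-2-{1-[(triisopropylsilyl)oxy]cyclopropyl}propan-2-ol | S1CCCSC1C[C@@](C)(O)C2(O[Si](C(C)C)(C(C)C)C(C)C)CC2 | intermediate (not isolated)
7 | fragment B, 2-[(2R)-2-[(triethylsilyl)oxy]-2-{1-[(triisopropylsilyl)oxy]cyclopropyl}propyl]-1,3-dithiane | S1CCCSC1C[C@@](C)(O[Si](CC)(CC)CC)C2(O[Si](C(C)C)(C(C)C)C(C)C)CC2 | intermediate
8 | (5S)-5-(hydroxymethyl)furan-2(5H)-one | OC[C@@H]1C=CC(=O)O1 | starting material
9 | fragment A, (5S)-5-{[(triethylsilyl)oxy]methyl}furan-2(5H)-one | CC[Si](CC)(CC)OC[C@@H]1C=CC(=O)O1 | intermediate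
10 | 2-lithio derivative of 7 (lithium on the dithiane carbon C8) | [Li]C1(SCCCS1)C[C@@](C)(O[Si](CC)(CC)CC)C2(O[Si](C(C)C)(C(C)C)C(C)C)CC2 | intermediate (not isolated)
11 | lithium lactone enolate from conjugate addition of 10 to 9 (C8 on C7 trans to the C6 CH2OTES group) | CC[Si](CC)(CC)OC[C@H]1OC(O[Li])=C[C@@H]1C3(C[C@@](C)(O[Si](CC)(CC)CC)C4(O[Si](C(C)C)(C(C)C)C(C)C)CC4)SCCCS3 | intermediate (not isolated)
12 | all-trans lactone adduct: γ-butyrolactone with CH2OTES on C6, the 1,3-dithiane carbon C8 on C7 (carrying CH2–C10(R)(CH3)(OTES)–[1-(OTIPS)cyclopropyl]) and CH2OPMB on C11; 6,7-trans and 7,11-trans | CC[Si](CC)(CC)OC[C@H]1OC(=O)[C@@H](COCc2ccc(OC)cc2)[C@@H]1C3(C[C@@](C)(O[Si](CC)(CC)CC)C4(O[Si](C(C)C)(C(C)C)C(C)C)CC4)SCCCS3 | intermediate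
13 | C5 aldehyde: as 12 with a formyl group on C6 in place of CH2OTES | O=C[C@H]1OC(=O)[C@@H](COCc2ccc(OC)cc2)[C@@H]1C3(C[C@@](C)(O[Si](CC)(CC)CC)C4(O[Si](C(C)C)(C(C)C)C(C)C)CC4)SCCCS3 | intermediate
14 | (Z)-iodoalkene: as 12 with (Z)-CH=C(I)CH3 on C6 (iodine cis to C6) | C/C(I)=C/[C@H]1OC(=O)[C@@H](COCc2ccc(OC)cc2)[C@@H]1C3(C[C@@](C)(O[Si](CC)(CC)CC)C4(O[Si](C(C)C)(C(C)C)C(C)C)CC4)SCCCS3 | intermediate
15 | C8 ketone: as 14 with the dithiane replaced by C=O | C/C(I)=C/[C@H]1OC(=O)[C@@H](COCc2ccc(OC)cc2)[C@@H]1C(=O)C[C@@](C)(O[Si](CC)(CC)CC)C3(O[Si](C(C)C)(C(C)C)C(C)C)CC3 | intermediate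
16 | β-hydroxy ketone: as 15 with free C10 tertiary hydroxyl | C/C(I)=C/[C@H]1OC(=O)[C@@H](COCc2ccc(OC)cc2)[C@@H]1C(=O)C[C@@](C)(O)C3(O[Si](C(C)C)(C(C)C)C(C)C)CC3 | intermediate
17 | O-diethylboryl derivative (boron chelate) of 16 | C/C(I)=C/[C@H]1OC(=O)[C@@H](COCc2ccc(OC)cc2)[C@@H]1C(=O)C[C@@](C)(OB(CC)CC)C3(O[Si](C(C)C)(C(C)C)C(C)C)CC3 | intermediate (not isolated)
18 | (8S,10R)-8,10-syn-diol | C/C(I)=C/[C@H]1OC(=O)[C@@H](COCc2ccc(OC)cc2)[C@@H]1[C@@H](O)C[C@@](C)(O)C3(O[Si](C(C)C)(C(C)C)C(C)C)CC3 | intermediate
19 | tiglic acid, (2E)-2-methylbut-2-enoic acid | C/C=C(\C)C(=O)O | starting material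
20 | (8S)-8-O-tiglate with free C10 hydroxyl and TIPS-protected cyclopropanol | C/C(I)=C/[C@H]1OC(=O)[C@@H](COCc2ccc(OC)cc2)[C@@H]1[C@@H](OC(=O)/C(C)=C/C)C[C@@](C)(O)C3(O[Si](C(C)C)(C(C)C)C(C)C)CC3 | intermediate
21 | cyclisation precursor: as 20 with free cyclopropanol | C/C(I)=C/[C@H]1OC(=O)[C@@H](COCc2ccc(OC)cc2)[C@@H]1[C@@H](OC(=O)/C(C)=C/C)C[C@@](C)(O)C3(O)CC3 | intermediate
22 | (4Z)-macrocycle: ten-membered carbocycle with C1 ketone, C4=C5 Z alkene, 8-tiglate, 10-hydroxy, 13-O-PMB, trans-fused 6,12-lactone | C/C=C(\C)C(=O)O[C@H]1C[C@@](C)(O)C(=O)CC/C(C)=C\[C@H]2OC(=O)[C@@H](COCc3ccc(OC)cc3)[C@@H]21 | intermediate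
23 | 13-alcohol: as 22 with free C13 hydroxyl | C/C=C(\C)C(=O)O[C@H]1C[C@@](C)(O)C(=O)CC/C(C)=C\[C@H]2OC(=O)[C@@H](CO)[C@@H]21 | intermediate
24 | 10,13-diacetate of 23 (4Z alkene) | C/C=C(\C)C(=O)O[C@H]1C[C@@](C)(OC(C)=O)C(=O)CC/C(C)=C\[C@H]2OC(=O)[C@@H](COC(C)=O)[C@@H]21 | intermediate
25 | CNP0305680.1 | C/C=C(\C)C(=O)O[C@H]1C[C@@](C)(OC(C)=O)C(=O)CC[C@@]2(C)O[C@H]2[C@H]2OC(=O)[C@@H](COC(C)=O)[C@@H]21 | target

**Totals and risks**
Total step count: 18. Longest linear sequence: 17 steps (steps 1–5 and 7–18).

Step 15 (bears the new-method label). What may go wrong: β-hydride elimination of the palladium homoenolate and intermolecular coupling may outrun the slow ten-membered ring closure. Fallback with known chemistry, setting out from 21 and coming back at 22: N-bromosuccinimide in THF at 0 °C opens the cyclopropanol to the β-bromo ketone F1, and Et3N eliminates HBr to give the vinyl ketone F2. Luche reduction (NaBH4, CeCl3·7H2O, MeOH, −78 °C) gives the allylic alcohol F3 as a mixture of C1 epimers that converge later. Hydroboration of the terminal alkene with 9-borabicyclo[3.3.1]nonane gives the B-alkylborane F4, which is added slowly to PdCl2(dppf), AsPh3 and Cs2CO3 in DMF/THF/H2O (B-alkyl Suzuki–Miyaura macrocyclisation) to give the macrocyclic 1-alcohol F5. Parikh–Doering oxidation (SO3·pyridine, DMSO, iPr2NEt) of the secondary alcohol then gives 22.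

Step 18. What may go wrong: mismatched double diastereoselection, in which the conformational bias of the ten-membered ring, or a background oxidation through a dioxirane of the substrate's own α-acetoxy ketone, erodes or reverses the facial selectivity, together with slow oxidation of a hindered alkene. Fallback, setting out from 24 and coming back at 25: if electrophiles prefer the β-face, N-bromosuccinimide in aqueous acetone forms the bromonium ion there and water opens it anti at the tertiary C4, giving the bromohydrin F6 (4α-OH, 5β-Br). Ag2O in THF then closes the oxirane with inversion at C5, placing the oxygen on the α-face as in 25.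

Step 12. What may go wrong: erosion of 1,3-syn selectivity, because the C10 methyl group is forced axial in the boron chelate and flanks the axial hydride trajectory. Fallback, setting out from 16 and coming back at 20: intramolecular hydride delivery with Me4NBH(OAc)3 in MeCN/AcOH at −30 °C (Evans–Saksena reduction, bulky cyclopropyl carbon equatorial) should give the 8-epi (8R,10R)-anti-diol F7. Mitsunobu esterification of F7 with tiglic acid 19 (PPh3, DIAD, toluene) then inverts C8 and gives 20 directly.

**Further compounds**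
F1 | step 15 | β-bromo ketone from ring opening of 21 | C/C(I)=C/[C@H]1OC(=O)[C@@H](COCc2ccc(OC)cc2)[C@@H]1[C@@H](OC(=O)/C(C)=C/C)C[C@@](C)(O)C(=O)CCBr
F2 | step 15 | vinyl ketone | C/C(I)=C/[C@H]1OC(=O)[C@@H](COCc2ccc(OC)cc2)[C@@H]1[C@@H](OC(=O)/C(C)=C/C)C[C@@](C)(O)C(=O)C=C
F3 | step 15 | allylic alcohol (C1 epimers) | C/C(I)=C/[C@H]1OC(=O)[C@@H](COCc2ccc(OC)cc2)[C@@H]1[C@@H](OC(=O)/C(C)=C/C)C[C@@](C)(O)C(O)C=C
F4 | step 15 | B-alkyl-9-borabicyclo[3.3.1]nonane (boron on C3) | C/C(I)=C/[C@H]1OC(=O)[C@@H](COCc2ccc(OC)cc2)[C@@H]1[C@@H](OC(=O)/C(C)=C/C)C[C@@](C)(O)C(O)CCB3C4CCCC3CCC4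
F5 | step 15 | macrocyclic 1-alcohol (C1 epimers) | C/C=C(\C)C(=O)O[C@H]1C[C@@](C)(O)C(O)CC/C(C)=C\[C@H]2OC(=O)[C@@H](COCc3ccc(OC)cc3)[C@@H]21
F6 | step 18 | bromohydrin (4α-hydroxy, 5β-bromo) | C/C=C(\C)C(=O)O[C@H]1C[C@@](C)(OC(C)=O)C(=O)CC[C@@](C)(O)[C@H](Br)[C@H]2OC(=O)[C@@H](COC(C)=O)[C@@H]21
F7 | step 12 | 8-epi (8R,10R)-8,10-anti-diol | C/C(I)=C/[C@H]1OC(=O)[C@@H](COCc2ccc(OC)cc2)[C@@H]1[C@H](O)C[C@@](C)(O)C3(O[Si](C(C)C)(C(C)C)C(C)C)CC3
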